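**Strategy.** The plan cuts ring D, the 2,2-dimethyldihydropyran fused to ring B, across two bonds at once: C3'-CH2–CH2 and O4'–CMe2. The feature exploited is the ortho pair of O4' and the benzylic CH2 on C3', which is a latent o-quinone methide. Next to it sits a CH2–CMe2 unit that is simply isobutene. The precursor is the finished (2S)-flavanone (rings A, B and C, 8-prenyl, O7 as MOM ether) whose ring B is a saligenin (4'-OH, 3'-CH2OH). Heating it in isobutene expels water, and an inverse-demand hetero-Diels–Alder reaction should close ring D, with oxygen bonding to the CMe2 carbon. C2 is set earlier by enantioselective palladium-catalysed conjugate addition of a boronic acid to an 8-prenylchromone.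

Key step: step 8

Remark on numbering: flavanone numbering is used (O1, C2, C3, C4, C4a, C5–C8, C8a; ring B C1'–C6'), and ring D is the pyran ring on C3'/C4'.

Assumption: the facial sense of the t-BuPyOx catalyst on chromones is taken to parallel that on cyclic enones, so the (R)-ligand is assigned to the (2S)-product; the antipodal ligand is equally available.

Step 1
Reactants: 1 2,4-dihydroxyacetophenone; 2 prenyl bromide (1-bromo-3-methylbut-2-ene)
Product: 3 2,4-dihydroxy-3-(3-methylbut-2-enyl)acetophenone
Conditions: KOH, H2O/MeOH, 0 °C to rt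
Reagents that add atoms: none
Why: Nuclear prenylation (C-alkylation of an ambident phenolate): in protic alkaline medium the resacetophenone anion should react with the soft allylic bromide mainly at C3, the carbon activated by both flanking oxygens, and the C5-, O- and bis-alkylated isomers are removed by chromatography.

Step 2
Reactants: 3 2,4-dihydroxy-3-(3-methylbut-2-enyl)acetophenone
Product: 4 2-hydroxy-4-(methoxymethoxy)-3-(3-methylbut-2-enyl)acetophenone
Conditions: MOMCl, K2CO3, acetone, rt
Reagents that add atoms: chloromethyl methyl ether (MOMCl) COCCl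
Why: Williamson-type etherification is selective for the 4-OH because the 2-OH is held in a strong hydrogen bond to the acetyl carbonyl and is much less nucleophilic under weak base.

Step 3
Reactants: 4 2-hydroxy-4-(methoxymethoxy)-3-(3-methylbut-2-enyl)acetophenone
Product: 6 7-(methoxymethoxy)-8-(3-methylbut-2-enyl)-4H-chromen-4-one, via enaminone 5 (not isolated)
Conditions: DMF-DMA, toluene, 100 °C; evaporate; AcOH, 60 °C
Reagents that add atoms: N,N-dimethylformamide dimethyl acetal (DMF-DMA) COC(OC)N(C)C
Why: Enaminone chromone synthesis: condensation of the methyl ketone with the formamide acetal supplies C2 of ring C, and in warm acetic acid the phenol adds to the protonated vinylogous amide in a 6-endo addition–elimination that expels dimethylamine under conditions mild enough for the MOM ether and the prenyl group.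

Step 4
Reactants: 7 5-bromo-2-hydroxybenzyl alcohol
Product: 8 6-bromo-2,2-dimethyl-4H-1,3-benzodioxine
Conditions: 2,2-dimethoxypropane, TsOH·H2O (cat.), acetone, rt
Reagents that add atoms: 2,2-dimethoxypropane COC(C)(C)OC
Why: Acid-catalysed transketalisation ties the phenol and the benzylic alcohol into a temporary six-membered isopropylidene ketal that removes both acidic protons for the lithiation and hides the quinone methide precursor until step 7.

Step 5
Reactants: 8 6-bromo-2,2-dimethyl-4H-1,3-benzodioxine
Product: 9 (2,2-dimethyl-4H-1,3-benzodioxin-6-yl)boronic acid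
Conditions: n-BuLi, THF, −78 °C; B(OiPr)3, −78 °C to rt; sat. aq. NH4Cl
Reagents that add atoms: triisopropyl borate CC(C)OB(OC(C)C)OC(C)C; water O
Why: Bromine–lithium exchange followed by electrophilic borylation and near-neutral hydrolysis of the borate is standard for aryl bromides, and the ketal is inert to n-BuLi at −78 °C and to the ammonium chloride quench.

Step 6
Reactants: 6 7-(methoxymethoxy)-8-(3-methylbut-2-enyl)-4H-chromen-4-one; 9 (2,2-dimethyl-4H-1,3-benzodioxin-6-yl)boronic acid
Product: 10 (2S)-2-(2,2-dimethyl-4H-1,3-benzodioxin-6-yl)-7-(methoxymethoxy)-8-(3-methylbut-2-enyl)chroman-4-one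
Conditions: Pd(OCOCF3)2 (5 mol %), (R)-t-BuPyOx (6 mol %), NH4PF6 (30 mol %), H2O (5 equiv), ClCH2CH2Cl, 60 °C
Reagents that add atoms: none
Why: Enantioselective conjugate addition of an arylboronic acid to a chromone under cationic divalent palladium/pyridine-oxazoline catalysis: transmetalation, migratory insertion of C2=C3 into the aryl–palladium bond on the face left open by the tert-butyl group of the (R)-ligand, and protonolysis of the palladium enolate should set C2 as S without any base that could reopen ring C.

Step 7
Reactants: 10 (2S)-2-(2,2-dimethyl-4H-1,3-benzodioxin-6-yl)-7-(methoxymethoxy)-8-(3-methylbut-2-enyl)chroman-4-one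
Product: 11 (2S)-2-[4-hydroxy-3-(hydroxymethyl)phenyl]-7-(methoxymethoxy)-8-(3-methylbut-2-enyl)chroman-4-one
Conditions: AcOH/H2O/THF 3:1:1, 40 °C
Reagents that add atoms: none
Why: Mild acid hydrolysis differentiates the two acetals, since the isopropylidene ketal ionises through a tertiary oxocarbenium ion far faster than the formaldehyde-derived MOM acetal, and the weakly acidic medium keeps C2 safe because ring C opens through a phenolate or an enolate.

Step 8
Reactants: 11 (2S)-2-[4-hydroxy-3-(hydroxymethyl)phenyl]-7-(methoxymethoxy)-8-(3-methylbut-2-enyl)chroman-4-one; 12 isobutene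
Product: 14 (2S)-2-(2,2-dimethylchroman-6-yl)-7-(methoxymethoxy)-8-(3-methylbut-2-enyl)chroman-4-one, via o-quinone methide 13 (not isolated)
Conditions: 12/toluene 1:1 (12 in large excess), 0.01 M in 11, degassed, steel autoclave, 160 °C
Reagents that add atoms: none
Why: On heating, the phenolic proton of 11 passes through the internal hydrogen bond to the neighbouring benzylic hydroxyl, water leaves, and ring B is dearomatised to the o-quinone methide 13 (C4'=O, C3'=CH2), which is present only at a low stationary concentration. As an electron-poor 1-oxadiene, 13 should take up the electron-rich 1,1-disubstituted alkene 12 in an inverse-electron-demand hetero-Diels–Alder reaction driven by rearomatisation of ring B; the closest known reaction type is the thermal chroman synthesis from o-hydroxybenzyl alcohols and unactivated alkenes. Ring D closes by an intermolecular, concerted but asynchronous [4+2] cycloaddition in which O4', C4', C3' and the exocyclic CH2 supply four ring atoms and 12 supplies two, so the CH2–CH2 bond and the O–CMe2 bond are made in the same event. Regioselectivity comes from the polarised transition state: the unsubstituted terminus of 12 bonds to the electrophilic methylene while the carbon that builds up tertiary cationic character bonds to oxygen, which allows only the 2,2-dimethyl isomer. No stereocentre is created, and C2 is a spectator that should keep its S configuration because the medium is neutral, non-polar and free of amine or metal salts, whereas opening of ring C needs an enolate, a phenolate or strong acid. Chemoselectivity is secured by the substrate: only ring B has a free phenol ortho to a CH2OH group, the MOM ether stops ring A from acting as a phenol nucleophile, the hindered trisubstituted 8-prenyl alkene at 0.01 M cannot compete with 12 used as cosolvent, and adducts of 13 with water or phenolic OH revert on heating while the cycloadduct does not.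

Step 9
Reactants: 14 (2S)-2-(2,2-dimethylchroman-6-yl)-7-(methoxymethoxy)-8-(3-methylbut-2-enyl)chroman-4-one
Product: 15 euchrenone a17
Conditions: TsOH·H2O (cat.), MeOH, 40 °C
Reagents that add atoms: none
Why: Acid-catalysed transacetalisation to methanol removes the phenolic MOM group under conditions in which the flavanone C2 does not epimerise and at a temperature too low for Markovnikov cyclisation of the weakly nucleophilic 7-OH onto the prenyl alkene.

**Compound list**

1 | 2,4-dihydroxyacetophenone | CC(=O)c1ccc(O)cc1O | starting material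
2 | prenyl bromide (1-bromo-3-methylbut-2-ene) | CC(C)=CCBr | starting material
3 | 2,4-dihydroxy-3-(3-methylbut-2-enyl)acetophenone | CC(=O)c1ccc(O)c(CC=C(C)C)c1O | intermediate
4 | 2-hydroxy-4-(methoxymethoxy)-3-(3-methylbut-2-enyl)acetophenone | CC(=O)c1ccc(OCOC)c(CC=C(C)C)c1O | intermediate
5 | (E)-3-(dimethylamino)-1-[2-hydroxy-4-(methoxymethoxy)-3-(3-methylbut-2-enyl)phenyl]prop-2-en-1-one (enaminone, not isolated) | CN(C)/C=C/C(=O)c1ccc(OCOC)c(CC=C(C)C)c1O | intermediate
6 | 7-(methoxymethoxy)-8-(3-methylbut-2-enyl)-4H-chromen-4-one | COCOc1ccc2C(=O)C=COc2c1CC=C(C)C | intermediate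
7 | 5-bromo-2-hydroxybenzyl alcohol | OCc1cc(Br)ccc1O | starting material
8 | 6-bromo-2,2-dimethyl-4H-1,3-benzodioxine | CC1(C)OCc2cc(Br)ccc2O1 | intermediate
9 | (2,2-dimethyl-4H-1,3-benzodioxin-6-yl)boronic acid | CC1(C)OCc2cc(B(O)O)ccc2O1 | intermediate
10 | (2S)-2-(2,2-dimethyl-4H-1,3-benzodioxin-6-yl)-7-(methoxymethoxy)-8-(3-methylbut-2-enyl)chroman-4-one | CC(C)=CCc1c(OCOC)ccc2c1O[C@H](c1ccc3c(c1)COC(C)(C)O3)CC2=O | intermediate
11 | (2S)-2-[4-hydroxy-3-(hydroxymethyl)phenyl]-7-(methoxymethoxy)-8-(3-methylbut-2-enyl)chroman-4-one | CC(C)=CCc1c(OCOC)ccc2c1O[C@H](c1ccc(O)c(CO)c1)CC2=O | intermediate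
12 | isobutene (2-methylpropene) | CC(C)=C | starting material
13 | (2S)-7-(methoxymethoxy)-8-(3-methylbut-2-enyl)-2-(3-methylidene-4-oxocyclohexa-1,5-dien-1-yl)chroman-4-one (o-quinone methide, not isolated) | CC(C)=CCc1c(OCOC)ccc2c1O[C@H](C1=CC(=C)C(=O)C=C1)CC2=O | intermediate
14 | (2S)-2-(2,2-dimethylchroman-6-yl)-7-(methoxymethoxy)-8-(3-methylbut-2-enyl)chroman-4-one | CC(C)=CCc1c(OCOC)ccc2c1O[C@H](c1ccc3c(c1)CCC(C)(C)O3)CC2=O | intermediate
15 | euchrenone a17, (2S)-2-(2,2-dimethylchroman-6-yl)-7-hydroxy-8-(3-methylbut-2-enyl)chroman-4-one | CC(C)=CCc1c(O)ccc2c1O[C@H](c1ccc3c(c1)CCC(C)(C)O3)CC2=O | target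

**Total step count:** 9.
**Longest linear sequence:** 7 (steps 1, 2, 3, 6, 7, 8, 9).

**Steps most likely to fail**

**Step 8.**
- What may go wrong: at the temperature the dehydration needs, ring C may open and reclose. This could happen by retro-oxa-Michael through the C4 enol, or by ionisation of the C2–O1 bond pushed by the free 4'-OH and pulled by the C4 acyl group. Either path would erode the configuration at C2.
- The quinone methide may also be lost to self-condensation before isobutene reaches it.
- Fallback, setting out from 11 and returning at 14: the oxidation level of C4 is changed for the duration of the cycloaddition.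
- Luche reduction of 11 (NaBH4, CeCl3·7H2O, MeOH, −20 °C) should give the 2,4-cis alcohol (2S,4S)-2-[4-hydroxy-3-(hydroxymethyl)phenyl]-7-(methoxymethoxy)-8-(3-methylbut-2-enyl)chroman-4-ol F1. This compound has neither an enolisable carbonyl nor an acyl-stabilised aryloxide leaving group, so it tolerates higher temperature and higher dilution.
- Thermolysis of this alcohol in isobutene/toluene should close ring D to (2S,4S)-2-(2,2-dimethylchroman-6-yl)-7-(methoxymethoxy)-8-(3-methylbut-2-enyl)chroman-4-ol F2.
- MnO2 (CH2Cl2, rt) then re-oxidises the benzylic C4 alcohol to 14.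

**Step 6.**
- What may go wrong: slow insertion of the electron-rich, 8-substituted chromone, competing protodeboronation of the electron-rich boronic acid, premature loss of the ketal to the trace acid released by the catalyst, or insufficient facial selectivity.
- Fallback, setting out from 8 and 4 and returning at 10: ring C is built by the chalcone route and the enantiomers are separated by catalytic kinetic resolution.
- Bromide 8 is lithiated (n-BuLi, THF, −78 °C) and formylated with DMF to 2,2-dimethyl-4H-1,3-benzodioxine-6-carbaldehyde F3.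
- Claisen–Schmidt condensation with 4 (KOH, EtOH, rt) should give (E)-3-(2,2-dimethyl-4H-1,3-benzodioxin-6-yl)-1-[2-hydroxy-4-(methoxymethoxy)-3-(3-methylbut-2-enyl)phenyl]prop-2-en-1-one F4.
- NaOAc in refluxing EtOH closes ring C by oxa-Michael addition to the racemic flavanone rac-2-(2,2-dimethyl-4H-1,3-benzodioxin-6-yl)-7-(methoxymethoxy)-8-(3-methylbut-2-enyl)chroman-4-one F5.
- Asymmetric transfer hydrogenation with RuCl[(R,R)-TsDPEN](p-cymene) and HCO2H/Et3N in EtOAc should reduce only the (2R)-enantiomer, giving (2R,4R)-2-(2,2-dimethyl-4H-1,3-benzodioxin-6-yl)-7-(methoxymethoxy)-8-(3-methylbut-2-enyl)chroman-4-ol F6. This alcohol is removed by chromatography, leaving 10.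

**Step 1.**
- What may go wrong: poor discrimination between C3, C5 and the oxygens of the ambident phenolate, and over-alkylation.
- Fallback, setting out from 1 and returning at 3: the prenyl group is delivered by a sigmatropic shift instead of direct C-alkylation.
- The non-chelated 4-OH of 1 is alkylated with 3-chloro-3-methylbut-1-yne (K2CO3, KI, CuI cat., acetone, reflux) to 2-hydroxy-4-(2-methylbut-3-yn-2-yloxy)acetophenone F7.
- Semihydrogenation (H2, Pd/CaCO3 poisoned with Pb(OAc)2, quinoline, EtOAc) gives 2-hydroxy-4-(2-methylbut-3-en-2-yloxy)acetophenone F8.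
- Heating in N,N-diethylaniline triggers an aromatic Claisen [3,3] rearrangement with allyl inversion. This should go to C3, the position favoured by the bond fixation of the chelated ring, and gives 3.

**Further compounds**

F1 | step 8 | (2S,4S)-2-[4-hydroxy-3-(hydroxymethyl)phenyl]-7-(methoxymethoxy)-8-(3-methylbut-2-enyl)chroman-4-ol | CC(C)=CCc1c(OCOC)ccc2c1O[C@H](c1ccc(O)c(CO)c1)C[C@@H]2O
F2 | step 8 | (2S,4S)-2-(2,2-dimethylchroman-6-yl)-7-(methoxymethoxy)-8-(3-methylbut-2-enyl)chroman-4-ol | CC(C)=CCc1c(OCOC)ccc2c1O[C@H](c1ccc3c(c1)CCC(C)(C)O3)C[C@@H]2O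
F3 | step 6 | 2,2-dimethyl-4H-1,3-benzodioxine-6-carbaldehyde | CC1(C)OCc2cc(C=O)ccc2O1
F4 | step 6 | (E)-3-(2,2-dimethyl-4H-1,3-benzodioxin-6-yl)-1-[2-hydroxy-4-(methoxymethoxy)-3-(3-methylbut-2-enyl)phenyl]prop-2-en-1-one | CC(C)=CCc1c(OCOC)ccc(C(=O)/C=C/c2ccc3c(c2)COC(C)(C)O3)c1O
F5 | step 6 | rac-2-(2,2-dimethyl-4H-1,3-benzodioxin-6-yl)-7-(methoxymethoxy)-8-(3-methylbut-2-enyl)chroman-4-one (racemate) | CC(C)=CCc1c(OCOC)ccc2c1OC(c1ccc3c(c1)COC(C)(C)O3)CC2=O
F6 | step 6 | (2R,4R)-2-(2,2-dimethyl-4H-1,3-benzodioxin-6-yl)-7-(methoxymethoxy)-8-(3-methylbut-2-enyl)chroman-4-ol | CC(C)=CCc1c(OCOC)ccc2c1O[C@@H](c1ccc3c(c1)COC(C)(C)O3)C[C@H]2O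
F7 | step 1 | 2-hydroxy-4-(2-methylbut-3-yn-2-yloxy)acetophenone | CC(=O)c1ccc(OC(C)(C)C#C)cc1O
F8 | step 1 | 2-hydroxy-4-(2-methylbut-3-en-2-yloxy)acetophenone | CC(=O)c1ccc(OC(C)(C)C=C)cc1O
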